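Each turn of either route to target spends one partner, so with 0.600 equiv of partner a target above 60.0% of the starting material is impossible here, and the question in each flask is what share of the partner meets starting material before it meets another partner.

    starting material + partner + target → 2 target (k1 = 4.2 × 10⁶ M⁻² s⁻¹, Ea1 = 9.00 kJ mol⁻¹)
    starting material + partner → target (k2 = 43 M⁻¹ s⁻¹, Ea2 = 39.0 kJ mol⁻¹)
    crystals ⇌ target, rate k3*(cs3 - [target]) while solid is left; crystals form when [target] > cs3 (cs3 = 0.017 mM, k3 = 0.75 s⁻¹)
    partner ⇌ dormant form (K4 = 0.41, k4 = 0.031 s⁻¹, Ea4 = 79.0 kJ mol⁻¹, ΔH4 = 3.00 kJ mol⁻¹)
    2 partner → homo dimer (k5 = 230 M⁻¹ s⁻¹, Ea5 = 40.0 kJ mol⁻¹)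
    (constants at 25 °C)

| setting | dawn | dusk | autumn | spring |
|---|---|---|---|---|
| starting material | 2.0 × 10⁻⁴ M (fed, over 2.5 min) | 2.0 × 10⁻⁴ M | 2.0 × 10⁻⁴ M (fed, over 2.5 min) | 2.0 × 10⁻⁴ M |
| partner | 0.600 equiv | 0.600 equiv | 0.600 equiv | 0.600 equiv (fed, over 2.5 min) |
| time | 4.0 min | 4.0 min | 4.0 min | 4.0 min |
| remark | the addition at 5 °C, then warmed to 25 °C; the feed brings no volume worth counting | everything together at the start at 5 °C, warmed to 25 °C at 2.5 min | all else is in the flask from the start; the feed brings no volume worth counting | all else is in the flask from the start; the feed brings no volume worth counting |
| temperature |  |  | 25 °C | 25 °C |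

- for target the crystals are counted in
- for a step with 2 of a species take k times the square, and two of it per event
- as a solid, counted per litre of solution: crystals
- constants are those at 25 °C; use the activation energies and enthalpies for any other temperature

1. the flask with the highest amount of target, in percent of the starting material charged ("all alike" if they lie within 1.5 percentage points) (dawn / dusk / autumn / spring / all alike)
2. final target, as a percentage of the starting material charged, in dawn
3. final target, as a percentage of the starting material charged, in dusk
4. final target, as a percentage of the starting material charged, in autumn
5. final target, as a percentage of the starting material charged, in spring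

I reckon spring first, where partner enters the full charge of starting material at 0.0480 mM min⁻¹. While crystals stand, dissolved target sits near 0.017 mM, so the two routes to target together drain partner as a pseudo-first-order step of 0.0229 s⁻¹ at full starting material.

Two extreme flasks can be solved in the head. Without dimerisation, spring's partner settles at 0.0350 mM and every fed partner becomes target. Without capture, it settles at 0.0417 mM and none does. The real spring has both exits open, so its level, 0.0237 mM, lies below both, and 67.7% of the partner is captured.

The correction is the starting material that this capture consumes. Taking its middle level lowers the drain to 0.0182 s⁻¹ and raises the level to 0.0264 mM. The capture ratio, which is partner captured per partner lost to dimerisation, a selectivity factor, is then 1.50. The share captured is the ratio over one plus the ratio, 60.1%, so I commit to 36.0% target in spring.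

In autumn the partner waits in the flask while starting material trickles in, and dimerisation alone takes it down to 0.0129 mM by the end of the feed. The first half-life of autumn's charged partner by this step alone is 18.1 s, and by then the feed has brought 12.1% of the starting material. With dissolved target taken at its solubility, the capture ratio in autumn at that moment is 0.100, lower than spring's, so I place autumn well below spring. Dawn and dusk run cold, and I leave them unreckoned.

The forecast names spring at 35%, with dusk 32%, dawn 19% and autumn 15%, on the ground that the outcome depends on “keeping free partner low while SM is high”.

The simulation puts spring highest at 35.5%, then dusk at 31.7%, dawn at 18.7% and autumn at 14.2%. Spring's partner at 2.50 min reads 21.5% of its charge, or 0.0258 mM, which gives a capture ratio of 1.53.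

The neighbour is autumn with 2.40 equiv of partner, 4.00 times the charge. Dimerisation alone brings its pool to 0.0141 mM at the end of the feed, against 0.0129 mM in autumn. Against full starting material, that level gives a capture ratio of 3.54, still above spring's, but the larger charge arrives at only 1.09 times autumn's level. The neighbour ends with 2.18 × 10⁻⁴ M homo dimer and 20.2% target, against 14.2% in autumn.

The constants are those of an exercise; what happens was integrated by code.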